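Early on, the amount of target per litre reads nearly the same in south and south-west, although their substrate charges differ. At 1.04 d south's fraction of its charge is 2.23 times south-west's, and south-west's charge is 2.21 times south's, so at that early time, with reagent and initiator held, you can move a fraction between these two charges by their ratio.

| flask | substrate | reagent | initiator | remark | time |
|---|---|---|---|---|---|
| south | 0.34 M | 1.5 M | 6 mM | run made earlier |  |
| south-west | 0.75 M | 1.5 M | 6 mM | run made earlier |  |
| east | 0.50 M | 3 M | 6 mM | run made earlier |  |
| flask | 0.50 M | 1.50 M | 6.0 mM |  | 15 d |

| run | time / d | target / % |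
|---|---|---|
| south | 1.04 | 26.5 |
| south | 1.67 | 33.7 |
| south | 3.00 | 39.6 |
| south | 5.00 | 40.4 |
| south | 10.0 | 38.5 |
| south-west | 1.04 | 11.9 |
| south-west | 1.67 | 15.0 |
| south-west | 3.00 | 16.7 |
| south-west | 5.00 | 15.9 |
| south-west | 10.0 | 10.0 |
| east | 1.04 | 30.4 |
| east | 1.67 | 35.4 |
| east | 3.00 | 39.9 |
| east | 5.00 | 39.5 |
| east | 10.0 | 37.8 |

(readings scatter by 0.5 percentage points)

- a reading or a percentage of target counts all its forms, free or not

- time up to 15 d at which target stands highest
- the amount of target, in percent of the substrate charged, at that time

This flask has south's reagent and initiator, so fold the runs into one number. Call it the carry-over share: south's top reading, 40.4 %, times south's charge over the flask's charge, which is 27.5 %. In words, it is the fraction of this flask's substrate that south's highest reading of target comes to. So I commit to a peak near 27.5 %, between 3.00 d and 5.00 d, where the runs top out.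

Is one number enough? Not quite. Folded to south-west's charge, the same amount gives 18.3 %, but south-west reads 16.7 %, which is 1.6 percentage points short against a scatter of 0.5 points. East differs from south in both reagent, at 3 M, and substrate, and it holds 1.69 times south's amount at 1.04 d; the early amount did not follow substrate between south and south-west, so this points to reagent. The number is therefore tied to south's reagent, and at south-west's larger substrate charge it reads high.

The forecast gives 26 % at 3.6 d, a little below my share, on the view that “Later loss of target is strongly substrate-dependent”.

The flask gives 28.5 % at 3.79 d, which is 1 point above the carry-over share. At 7.59 d the flask still holds 26.6 %.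

    initiator → 2 initiating radical (k = 2.80 × 10⁻⁴ min⁻¹)
    substrate + initiating radical → capped initiator + first chain carrier (k = 1.40 × 10⁵ M⁻¹ min⁻¹)
    reagent + first chain carrier → target + second chain carrier (k = 1500 M⁻¹ min⁻¹)
    substrate + second chain carrier → by-product + first chain carrier (k = 7600 M⁻¹ min⁻¹)
    first chain carrier → ended carrier (k = 31.0 min⁻¹)
    2 first chain carrier → ended chains A (k = 8.00 × 10⁶ M⁻¹ s⁻¹)
    2 second chain carrier → ended chains B (k = 3.00 × 10⁶ M⁻¹ s⁻¹)
    substrate + target ⇌ idle adduct, settled at all times (K = 4.70 M⁻¹)
    substrate + target → side product (k = 0.00230 M⁻¹ min⁻¹)

Taken in straight proportion to reagent, a rough guess since east's early amount rose less than its reagent, the share for the neighbour flask charged with 0.38 M reagent comes to 6.96 %; that neighbour's best is 6.77 %.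

All runs are simulated with constants of no real substance; the scatter is artificial.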